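(All runs come from a simulation from invented constants; scatter was added.)

One unit of initiator begins at most one chain, so the chains begun in a flask stay within the initiator charged. The average length therefore stays at or above a floor: the fraction of free monomer in chains, multiplied by the free monomer charged per initiator charged. I call that multiplier the charge length, 10.0 units, and it is the same for spring and dawn, which have the same loading.

| flask | free monomer | initiator | remark | time |
|---|---|---|---|---|
| beta | 0.059 M | 15 mol% | run made earlier |  |
| alpha | 0.059 M | 20 mol% | run made earlier |  |
| spring | 0.059 M | 10 mol% |  | 2.5 h |
| dawn | 0.020 M | 10 mol% |  | 2.5 h |

- beta (time / min: monomer in chains / %): 1.50: 3.4; 5.00: 8.5; 8.00: 15.4; 12.0: 23.5; 20.0: 38.9; 25.0: 47.0; 30.0: 53.9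
- alpha (time / min: monomer in chains / %): 4.00: 9.8; 8.00: 21.6; 12.0: 30.8; 15.0: 38.1; 20.0: 47.4; 25.0: 56.1; 30.0: 64.0

(readings scatter by 0.5 percentage points)

- which of the two ends with the longer chains by the average number of monomer units in a chain (chains begun, living or dead) ("neither" if they lie within 10%) (spring / dawn / neither)
- average number of monomer units in a chain (chains begun, living or dead) at the end, spring
- average number of monomer units in a chain (chains begun, living or dead) at the end, dawn

- the average divides the monomer in chains by the number of chains begun, living and dead together
- the earlier runs do not show the number of chains; that part of a forecast is a guess

To find the fraction reached in spring, I treat the loss of free monomer as first order in free monomer (pseudo-first-order) with a constant proportional to the initiator, and I read that constant two ways. The last beta reading gives 0.0258 min⁻¹, which becomes 0.0172 min⁻¹ when scaled to the loading of spring. The last alpha reading, scaled the same way, gives 0.0170 min⁻¹. These come from separate runs at different loadings and they agree, so I trust the reading. After 2.5 h, I then reckon about 92.4% in chains for spring, and its floor comes to about 9.24 units. Dawn has the same loading on 0.020 M of free monomer, so its initiator concentration scales with that charge, and the constant is 0.00583 min⁻¹. For dawn that gives about 58.3% in chains and an estimated floor of about 5.83 units. The height above these floors depends on how many chains begin, and the earlier runs do not show that.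

The forecast says spring ends longer, with 9.4 units in spring and 6.3 in dawn, and it adds: “Nearly all initiator should have started chains in both, though this is a guess.” Its figure for dawn lies above my floor.

The flask gives spring as the longer, with 12.0 units in spring and 8.92 in dawn.

    free monomer + initiator → living end + monomer in chains (k = 0.0300 L mol⁻¹ s⁻¹)
    initiator → spent initiator (k = 4.20 × 10⁻⁴ s⁻¹)
    free monomer + living end → monomer in chains + living end, rate k3*[living end]*[free monomer] (k = 0.0710 L mol⁻¹ s⁻¹)

At the end of spring 94.5% stands in chains, so the floor is 9.45 units, and floor over length puts the share of initiator that began a chain at 0.787. In dawn, the second flask, 50.9% in chains gives a floor of 5.09 units, and the share is smaller, 0.571. Dawn ends shorter than spring because of its lower concentration of free monomer: with that difference taken away, dawn ends at 12.0 units instead of 8.92.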